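**The question.** The free catalyst is single-handed, and I wanted to know how long it must work on this racemate.

| flask | left-handed substrate | right-handed substrate | coupling partner | precatalyst | remark | time |
|---|---|---|---|---|---|---|
| epsilon | 0.15 M | 0.15 M | 0.90 M | 1.6 mM | run made earlier |  |
| flask | 0.30 M | 0.30 M | 0.900 M | 1.6 mM |  | 4.0 min |

epsilon run (percent of the left-handed substrate and right-handed substrate together charged)

| time / s | right-handed substrate / % | left-handed substrate / % |
|---|---|---|
| 10.0 | 49.7 | 46.4 |
| 12.0 | 50.2 | 45.8 |
| 20.0 | 49.5 | 40.9 |
| 25.0 | 49.2 | 37.9 |

(scatter of a reading: 0.5 percentage points)

- free catalyst is single-handed; left-handed substrate and right-handed substrate are mirror images of each other, charged as a racemate, each of them at the stated concentration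
- the numbers in the tables scatter with a standard deviation of 0.5 percentage points
- on the list of suspects stand: coupling partner <-> dormant form; precatalyst -> free catalyst; coupling partner + free catalyst -> spent catalyst; coupling partner + free catalyst + left-handed substrate -> free catalyst + left-handed product; coupling partner + free catalyst + right-handed substrate -> free catalyst + right-handed product

- whether the excess of right-handed substrate over left-handed substrate among what is left of the two reaches 90% by 4.0 min (yes / no)
- the highest excess of right-handed substrate over left-handed substrate among what is left of the two up to 4.0 min

**The target.** I turned the question round and asked what the flask must achieve to reach the excess. An excess of 90% means that the left-handed substrate left is 0.0526 of the right-handed substrate left. The logarithm of right-handed over left-handed must therefore climb from zero to 2.94. I called its rate of climb the sorting constant, which is the pseudo-first-order constant of the left-handed substrate less that of the right-handed. The average sorting constant needed, 0.0123 s⁻¹, is that climb divided by the time allowed.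

**The reading.** Between 10.0 s and 25.0 s the epsilon run climbed at 0.0128 s⁻¹, a little more than needed. Stopping at 20.0 s gave 0.0122 s⁻¹, a little less, so the scatter spans the line. By 10.0 s the logarithm in the epsilon run read 0.0687, less than the 0.128 a steady constant gives, so in that run the constant had read lower at the start. Against that, this flask's left-handed substrate equals a third of the partner charge. I leaned narrowly to yes.

**The forecast.** It said no, with a top of 77%, and noted that “Catalyst death and partner going dormant cannot be seen in 25 s”.

**The result.** The flask answered yes, reaching 90% at 3.55 min, with a top of 92.3%. Its free catalyst went from 4.92% of the catalyst charged at 0.400 min to 8.27% at 2.00 min, while its partner fell from 68.5% to 38.8% of its charge.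

    coupling partner ⇌ dormant form (K = 0.778, k = 0.0149 s⁻¹)
    precatalyst → free catalyst (k = 0.00420 s⁻¹)
    coupling partner + free catalyst → spent catalyst (k = 0.0903 L mol⁻¹ s⁻¹)
    coupling partner + free catalyst + left-handed substrate → free catalyst + left-handed product (k = 322 L² mol⁻² s⁻¹)
    coupling partner + free catalyst + right-handed substrate → free catalyst + right-handed product (k = 6.24 L² mol⁻² s⁻¹)

At 4.00 min the flask kept 3.7% of its left-handed charge and 94% of its right-handed charge, an average sorting constant of 0.0134 s⁻¹, more than the 0.0123 s⁻¹ needed.

The runs are calculated for an exercise, and the scatter is random.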